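The numbers come from no measurement.

I decided to follow one molecule of substrate through Monday's flask, the coldest, and to ask its chances at each fork before ranking the flasks.

| flask | substrate | temperature | time |
|---|---|---|---|
| Thursday's | 32 mM | 70 °C | 5.0 d |
| Wednesday's | 32 mM | 30 °C | 5.0 d |
| Monday's | 32 mM | 10 °C | 5.0 d |
| Friday's | 32 mM | 50 °C | 5.0 d |

    substrate ⇌ target (K1 = 0.35, k1 = 0.084 min⁻¹, Ea1 = 91.0 kJ mol⁻¹, ΔH1 = −16.0 kJ mol⁻¹)
    substrate ⇌ third isomer (K2 = 2.9, k2 = 0.045 min⁻¹, Ea2 = 101 kJ mol⁻¹, ΔH2 = −56.0 kJ mol⁻¹)
    crystals ⇌ target, rate k3*(cs3 - [target]) while solid is left; crystals form when [target] > cs3 (cs3 = 1.5 mM, k3 = 0.22 min⁻¹)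
    target → over-reaction product (k4 = 8.7 × 10⁻⁵ min⁻¹, Ea4 = 116 kJ mol⁻¹)
    substrate ⇌ isomer of the product (K5 = 3.0, k5 = 0.0038 min⁻¹, Ea5 = 93.0 kJ mol⁻¹, ΔH5 = −52.0 kJ mol⁻¹)
    (constants at 50 °C)

- target is meant together with its crystals
- solid, in amounts per volume of the solution: crystals
- constants are those at 50 °C; use the activation energies and enthalpies for any other temperature

* the flask that comes out highest in amount of target, in percent of the substrate charged, or "all alike" when all lie within 1.5 percentage points (Thursday's / Wednesday's / Monday's / Friday's / all alike)
* target at the end, in percent of the substrate charged, Thursday's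
* target at the end, in percent of the substrate charged, Wednesday's
* target at the end, in percent of the substrate charged, Monday's
* target at the end, in percent of the substrate charged, Friday's

I began with the constants at 10 °C, since the scheme gives them at 50 °C. Substrate goes to target with 7.02 × 10⁻⁴ min⁻¹, to the third isomer with 2.22 × 10⁻⁴ min⁻¹, and to the isomer of the product with 2.86 × 10⁻⁵ min⁻¹.

1. I took the main step first. In Monday's flask, while crystals stand, c(target) in solution stays at the solubility, so c(substrate) falls towards the level where the step balances, 1.85 mM. The relaxation half-life of this pair, 0.307 d, is shorter than the 5.0 d allowed. With this step by itself, target including crystals reaches 94.2%.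

2. Next I added the third isomer. A molecule now reaches a fork, and in Monday's flask target is the faster exit, taking 76.0% of the molecules.

3. Adding the isomer of the product gives the full fork. The fork share is the chance that a molecule leaving substrate enters target, which is the target step's rate constant over the sum of the three forward rate constants (the selectivity of the fork). In Monday's flask it is 73.7%. Applied to the substrate that can leave, it gives 69.4%.

4. Then came the rest. For the time to the balance level I reckoned a one-way decay, 2.08 d; this leaves out the return from target, so the real arrival lies later, and I used the figure as a rough split of the run. After that split my reckoning has substrate still feeding both isomers, at 0.668 mM d⁻¹, with the crystals paying for this leak. The over-reaction costs 0.00659% of the charge. My figure for Monday's target is 63.3%, a case of kinetic control.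

5. To rank the flasks I used the drain time, the charge over the one-way leak. It is 47.9 d for Monday's, longer than 5.0 d, and 1.85 d for Wednesday's, shorter than 5.0 d. The ranking gives Monday's. This figure ignores the return from the isomers, so I committed to no target value for the other flasks.

The forecast named Monday's with 62.5%, and gave 9.5% for Thursday's, 3.2% for Wednesday's and 4.7% for Friday's. Its ground for Monday's was that “the crystals stay kinetically trapped for the full five days”. It went further than I did, with figures for the three flasks I left without one.

The simulation gave Monday's as highest, at 63.1%, against 10.2% for Thursday's, 3.04% for Wednesday's and 4.70% for Friday's. Monday's flask held 58.5% as crystals at 5.00 d, but at 50.0 d its target was down to 4.65%, so its yield is a harvest to be taken in time. Its target ended 11 percentage points under the fork share of 73.7%. A neighbour of Monday's flask, at the same temperature and so with the same share but charged with 130 mM, reckons to 71.6%, and it stood at 71.2%.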